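**Retrosynthetic overview**

1. The target comes from the saturated tricycle 39 by α-methylenation, desilylation and acetylation; 39 comes from hydrogenation of the diene 38, in which ring B (seven-membered lactone) and ring C (fourteen-membered carbocycle) are closed in one double ring-closing metathesis (C13=C14 and C9=C10) of the tetraene ester 36.
2. Ester 36 is cut at O–C16 into acid 26 (C1–C8 with ring A) and the tertiary alcohol 30 (C10–C13); C8 is set by chelation-controlled vinyl addition, C1 by auxiliary-controlled vinyl 1,4-addition, C3 by allylboration, C11/C12 from a C2-symmetric divinyl diol.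
3. Ring A (oxolane O, C4, C5, C6, C7) is made first, by closing the C4–C5 bond: a rhodium carbene at C5 (diazoketone, C6 as carbonyl) inserts into the tertiary C4–H bond of the open ether C7–O–C4H(CH3)(CH2OBn).
4. Enabling feature: the ring A oxygen is flanked by the fully substituted C4 and by C7; in the open ether the C4–H bond is tertiary, α to that oxygen and exactly 1,5 to C5, so insertion is five-membered and stereoretentive and transfers the lactate-derived configuration to C4.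
5. Order of ring formation: ring A (step 7), then rings B and C together (step 24).

Key step: step 7

Remark (numbering, abbreviations, assumptions): cembrane numbering is used. C1 is the ring CH that carries the lactone α-carbon C15 (C15 bears the exocyclic CH2, C16 is the lactone C=O). Ring C runs C1, C2 (CH2), C3 (CHOAc), C4 (C–CH3), C5, C6, C7 (CH–O), C8 (C(CH3)OH), C9, C10, C11 (CHOAc), C12 (C(CH3)–O–C16), C13, C14. Ring A is the oxolane O/C4–C7; ring B is the lactone O/C12/C13/C14/C1/C15/C16. TES is triethylsilyl, TBS is tert-butyldimethylsilyl. (3R,4R)-Hexa-1,5-diene-3,4-diol and (−)-B-allyldiisopinocampheylborane are assumed to be purchasable. The geometry of the C9=C10 alkene in 38 is irrelevant because it is hydrogenated.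

**Route**

Step 1
Reactants: 1 (2S)-1-(benzyloxy)propan-2-ol; 2 bromoacetic acid
Product: 3 {[(2S)-1-(benzyloxy)propan-2-yl]oxy}acetic acid
Conditions: NaH (2.5 equiv), THF, 0 °C to 60 °C; then 1 M HCl
Reagents that add atoms: none
Why: Williamson ether synthesis; the secondary alkoxide displaces bromide from sodium bromoacetate by SN2 and the C4 carbinol centre is not touched.

Step 2
Reactants: 3 {[(2S)-1-(benzyloxy)propan-2-yl]oxy}acetic acid; 4 (4S)-4-benzyl-1,3-oxazolidin-2-one
Product: 6 (4S)-4-benzyl-3-({[(2S)-1-(benzyloxy)propan-2-yl]oxy}acetyl)-1,3-oxazolidin-2-one, via mixed pivalic anhydride 5 (not isolated)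
Conditions: pivaloyl chloride, Et3N, THF, −20 °C; then 4, LiCl, −20 °C to rt
Reagents that add atoms: none
Why: N-acylation of the oxazolidinone through a mixed anhydride; the hindered pivaloyl carbonyl directs attack to the alkoxyacetyl carbonyl.

Step 3
Reactants: 6 (4S)-4-benzyl-3-({[(2S)-1-(benzyloxy)propan-2-yl]oxy}acetyl)-1,3-oxazolidin-2-one; 7 acetaldehyde
Product: 9 (4S)-4-benzyl-3-[(2S,3R)-2-{[(2S)-1-(benzyloxy)propan-2-yl]oxy}-3-hydroxybutanoyl]-1,3-oxazolidin-2-one, via dibutylboron Z-enolate 8 (not isolated)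
Conditions: Bu2BOTf, Et3N, CH2Cl2, −78 °C to 0 °C; then 7, −78 °C to 0 °C; pH 7 buffer, MeOH, H2O2
Reagents that add atoms: none
Why: Evans syn glycolate aldol; the Z boron enolate reacts through a chair (Zimmerman–Traxler) transition state on the face away from the benzyl group, setting C7 (2S here, R in the target numbering) and a temporary carbinol at C8.

Step 4
Reactants: 9 (4S)-4-benzyl-3-[(2S,3R)-2-{[(2S)-1-(benzyloxy)propan-2-yl]oxy}-3-hydroxybutanoyl]-1,3-oxazolidin-2-one
Product: 10 (4S)-4-benzyl-3-[(2S,3R)-2-{[(2S)-1-(benzyloxy)propan-2-yl]oxy}-3-(triethylsilyloxy)butanoyl]-1,3-oxazolidin-2-one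
Conditions: TESOTf, 2,6-lutidine, CH2Cl2, −78 °C to 0 °C
Reagents that add atoms: triethylsilyl trifluoromethanesulfonate, CC[Si](CC)(CC)OS(=O)(=O)C(F)(F)F
Why: silyl ether formation; the C8 hydroxyl must be masked so that it cannot undergo O–H insertion in step 7.

Step 5
Reactants: 10 (4S)-4-benzyl-3-[(2S,3R)-2-{[(2S)-1-(benzyloxy)propan-2-yl]oxy}-3-(triethylsilyloxy)butanoyl]-1,3-oxazolidin-2-one
Product: 11 (2S,3R)-2-{[(2S)-1-(benzyloxy)propan-2-yl]oxy}-3-(triethylsilyloxy)butanoic acid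
Conditions: LiOH, H2O2, THF/H2O, 0 °C; Na2SO3; then 1 M HCl to pH 3
Reagents that add atoms: hydrogen peroxide (as LiOOH), OO
Why: hydroperoxide cleavage of the imide at the exocyclic carbonyl, without epimerisation at C7; the auxiliary 4 is recovered.

Step 6
Reactants: 11 (2S,3R)-2-{[(2S)-1-(benzyloxy)propan-2-yl]oxy}-3-(triethylsilyloxy)butanoic acid
Product: 13 (3S,4R)-3-{[(2S)-1-(benzyloxy)propan-2-yl]oxy}-1-diazo-4-(triethylsilyloxy)pentan-2-one, via isobutyl carbonic mixed anhydride 12 (not isolated)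
Conditions: isobutyl chloroformate, N-methylmorpholine, THF, −20 °C; then CH2N2, Et2O, 0 °C to rt
Reagents that add atoms: diazomethane, C=[N+]=[N-]
Why: acylation of diazomethane by a mixed anhydride (first stage of the Arndt–Eistert sequence) gives the α-alkoxy diazomethyl ketone under neutral conditions.

Step 7
Reactants: 13 (3S,4R)-3-{[(2S)-1-(benzyloxy)propan-2-yl]oxy}-1-diazo-4-(triethylsilyloxy)pentan-2-one
Product: 14 (2S,5R)-5-[(benzyloxy)methyl]-5-methyl-2-[(1R)-1-(triethylsilyloxy)ethyl]oxolan-3-one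
Conditions: Rh2(OAc)4 (1 mol %), CH2Cl2, rt, slow addition of 13
Reagents that add atoms: none
Why: Dirhodium tetraacetate extrudes N2 from 13 to give an electrophilic divalent-rhodium carbene at C5, which inserts in one concerted three-centre step into the C4–H bond held 1,5 to it by the C7–O–C4 ether, forming the C4–C5 bond and releasing the catalyst. The closest known reaction type is the dirhodium-carboxylate-catalysed C–H insertion of α-alkoxy diazomethyl ketones next to the ether oxygen, which gives oxolan-3-ones. Ring A is closed by 1,5-insertion through a five-membered cyclic transition state, with no ylide intermediate. The new fully substituted stereocentre C4 is formed with retention of the C4–H configuration, so the (S)-carbinol of 1 becomes (R)-C4 with its CH3 cis to the C7 side chain, while C7 (from step 3) is not touched. The step needs site selectivity for the tertiary α-oxygenated C4–H over the C3 methylene (six-membered path), the C8 methyl and the silyl C–H bonds, and over ylide formation at the silyl ether oxygen; the five-membered transition state, the activation of the tertiary C–H by the adjacent oxygen and the low basicity and bulk of the TES ether oxygen should secure it, and slow addition suppresses carbene dimerisation.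

Step 8
Reactants: 14 (2S,5R)-5-[(benzyloxy)methyl]-5-methyl-2-[(1R)-1-(triethylsilyloxy)ethyl]oxolan-3-one
Product: 16 (2R,5R)-2-[(benzyloxy)methyl]-2-methyl-5-[(1R)-1-(triethylsilyloxy)ethyl]oxolane, via tosylhydrazone 15 (not isolated)
Conditions: TsNHNH2, MeOH, rt; then catecholborane, CHCl3, 0 °C; NaOAc·3H2O, reflux
Reagents that add atoms: none
Why: deoxygenation of the C6 ketone by hydride reduction of its tosylhydrazone and loss of sulfinate and N2 from the diazene; the conditions are mild enough that C7 should not epimerise.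

Step 9
Reactants: 16 (2R,5R)-2-[(benzyloxy)methyl]-2-methyl-5-[(1R)-1-(triethylsilyloxy)ethyl]oxolane
Product: 17 {(2R,5R)-2-methyl-5-[(1R)-1-(triethylsilyloxy)ethyl]oxolan-2-yl}methanol
Conditions: H2 (1 atm), Pd/C (10 %), EtOAc, rt
Reagents that add atoms: none
Why: hydrogenolysis of the benzyl ether; no alkene is present yet and the TES ether is stable in EtOAc.

Step 10
Reactants: 17 {(2R,5R)-2-methyl-5-[(1R)-1-(triethylsilyloxy)ethyl]oxolan-2-yl}methanol
Product: 18 (2R,5R)-2-methyl-5-[(1R)-1-(triethylsilyloxy)ethyl]oxolane-2-carbaldehyde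
Conditions: Dess–Martin periodinane, CH2Cl2, 0 °C to rt
Reagents that add atoms: none
Why: Dess–Martin oxidation of the primary alcohol to the C3 aldehyde, which has no α-hydrogen and cannot epimerise.

Step 11
Reactants: 18 (2R,5R)-2-methyl-5-[(1R)-1-(triethylsilyloxy)ethyl]oxolane-2-carbaldehyde
Product: 19 (1S)-1-{(2R,5R)-2-methyl-5-[(1R)-1-(triethylsilyloxy)ethyl]oxolan-2-yl}but-3-en-1-ol
Conditions: (−)-Ipc2B(allyl), Et2O, −78 °C; then NaOH, H2O2
Reagents that add atoms: (−)-B-allyldiisopinocampheylborane, C=CCB([C@@H]1C[C@@H]2C[C@H]([C@H]1C)C2(C)C)[C@@H]1C[C@@H]2C[C@H]([C@H]1C)C2(C)C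
Why: Brown allylboration; the reagent derived from (+)-α-pinene delivers allyl to the Si face of the aldehyde through a chair transition state and sets C3 as S under reagent control.

Step 12
Reactants: 19 (1S)-1-{(2R,5R)-2-methyl-5-[(1R)-1-(triethylsilyloxy)ethyl]oxolan-2-yl}but-3-en-1-ol
Product: 20 tert-butyl(dimethyl){[(1S)-1-{(2R,5R)-2-methyl-5-[(1R)-1-(triethylsilyloxy)ethyl]oxolan-2-yl}but-3-en-1-yl]oxy}silane
Conditions: TBSOTf, 2,6-lutidine, CH2Cl2, −78 °C to 0 °C
Reagents that add atoms: tert-butyldimethylsilyl trifluoromethanesulfonate, CC(C)(C)[Si](C)(C)OS(=O)(=O)C(F)(F)F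
Why: silylation of the hindered C3 hydroxyl with a group that survives the later selective removal of the TES ether.

Step 13
Reactants: 21 acrylic acid; 4 (4S)-4-benzyl-1,3-oxazolidin-2-one
Product: 23 (4S)-4-benzyl-3-(prop-2-enoyl)-1,3-oxazolidin-2-one, via acrylic pivalic anhydride 22 (not isolated)
Conditions: pivaloyl chloride, Et3N, THF, −20 °C; then 4, LiCl, −20 °C to rt
Reagents that add atoms: none
Why: N-acylation of the oxazolidinone through a mixed anhydride, a standard preparation of N-enoyl imides.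

Step 14
Reactants: 20 tert-butyl(dimethyl){[(1S)-1-{(2R,5R)-2-methyl-5-[(1R)-1-(triethylsilyloxy)ethyl]oxolan-2-yl}but-3-en-1-yl]oxy}silane; 23 (4S)-4-benzyl-3-(prop-2-enoyl)-1,3-oxazolidin-2-one
Product: 24 (4S)-4-benzyl-3-[(2E,5S)-5-(tert-butyldimethylsilyloxy)-5-{(2R,5R)-2-methyl-5-[(1R)-1-(triethylsilyloxy)ethyl]oxolan-2-yl}pent-2-enoyl]-1,3-oxazolidin-2-one
Conditions: second-generation Hoveyda–Grubbs catalyst RuCl2(H2IMes)(=CH-C6H4-2-OiPr) (5 mol %), 23 (3 equiv), CH2Cl2, 40 °C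
Reagents that add atoms: none
Why: olefin cross-metathesis of a terminal alkene with an acryloyl imide, which gives the conjugated E-alkene selectively.

Step 15
Reactants: 24 (4S)-4-benzyl-3-[(2E,5S)-5-(tert-butyldimethylsilyloxy)-5-{(2R,5R)-2-methyl-5-[(1R)-1-(triethylsilyloxy)ethyl]oxolan-2-yl}pent-2-enoyl]-1,3-oxazolidin-2-one
Product: 25 (4S)-4-benzyl-3-[(3R,5S)-5-(tert-butyldimethylsilyloxy)-3-ethenyl-5-{(2R,5R)-2-methyl-5-[(1R)-1-(triethylsilyloxy)ethyl]oxolan-2-yl}pentanoyl]-1,3-oxazolidin-2-one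
Conditions: vinylmagnesium bromide, CuBr·SMe2 (20 mol %), THF/Me2S, −78 °C to −30 °C; NH4Cl
Reagents that add atoms: vinylmagnesium bromide, C=C[Mg]Br
Why: copper-catalysed 1,4-addition of a Grignard reagent to an N-enoyl oxazolidinone; in the magnesium-chelated s-cis imide the vinyl group adds to the face away from the benzyl group and sets C1.

Step 16
Reactants: 25 (4S)-4-benzyl-3-[(3R,5S)-5-(tert-butyldimethylsilyloxy)-3-ethenyl-5-{(2R,5R)-2-methyl-5-[(1R)-1-(triethylsilyloxy)ethyl]oxolan-2-yl}pentanoyl]-1,3-oxazolidin-2-one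
Product: 26 (3R,5S)-5-(tert-butyldimethylsilyloxy)-3-ethenyl-5-{(2R,5R)-2-methyl-5-[(1R)-1-(triethylsilyloxy)ethyl]oxolan-2-yl}pentanoic acid
Conditions: LiOH, H2O2, THF/H2O, 0 °C; Na2SO3; then 1 M HCl to pH 3
Reagents that add atoms: hydrogen peroxide (as LiOOH), OO
Why: hydroperoxide cleavage of the imide; C1 is β to the carbonyl and cannot epimerise, and the auxiliary 4 is recovered.

Step 17
Reactants: 27 (3R,4R)-hexa-1,5-diene-3,4-diol
Product: 28 (3R,4R)-4-(tert-butyldimethylsilyloxy)hexa-1,5-dien-3-ol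
Conditions: NaH (1.0 equiv), THF, 0 °C; then TBSCl (1.0 equiv), rt
Reagents that add atoms: tert-butyldimethylsilyl chloride, CC(C)(C)[Si](C)(C)Cl
Why: monosilylation of a C2-symmetric diol through its mono-alkoxide; both hydroxyls are equivalent, so one product forms, and the silylated carbinol becomes C11.

Step 18
Reactants: 28 (3R,4R)-4-(tert-butyldimethylsilyloxy)hexa-1,5-dien-3-ol
Product: 29 (4R)-4-(tert-butyldimethylsilyloxy)hexa-1,5-dien-3-one
Conditions: Dess–Martin periodinane, NaHCO3, CH2Cl2, 0 °C; used at once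
Reagents that add atoms: none
Why: Dess–Martin oxidation under buffered, non-basic conditions, so that the doubly activated C11–H does not enolise.

Step 19
Reactants: 29 (4R)-4-(tert-butyldimethylsilyloxy)hexa-1,5-dien-3-one
Product: 30 (3R,4R)-4-(tert-butyldimethylsilyloxy)-3-methylhexa-1,5-dien-3-ol
Conditions: MeLi, CeCl3, THF, −78 °C; NH4Cl
Reagents that add atoms: methyllithium, [Li]C
Why: 1,2-addition of the non-basic organocerium reagent to the enone; the non-chelating silyloxy group sits anti to the incoming methyl (polar Felkin–Anh model), which sets C12 as R next to (R)-C11.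

Step 20
Reactants: 26 (3R,5S)-5-(tert-butyldimethylsilyloxy)-3-ethenyl-5-{(2R,5R)-2-methyl-5-[(1R)-1-(triethylsilyloxy)ethyl]oxolan-2-yl}pentanoic acid; 30 (3R,4R)-4-(tert-butyldimethylsilyloxy)-3-methylhexa-1,5-dien-3-ol
Product: 33 (3R,4R)-4-(tert-butyldimethylsilyloxy)-3-methylhexa-1,5-dien-3-yl (3R,5S)-5-(tert-butyldimethylsilyloxy)-3-ethenyl-5-{(2R,5R)-2-methyl-5-[(1R)-1-(triethylsilyloxy)ethyl]oxolan-2-yl}pentanoate, via acid chloride 31 (not isolated), via lithium alkoxide 32 (not isolated)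
Conditions: 26, 1-chloro-N,N,2-trimethylprop-1-en-1-amine, CH2Cl2, 0 °C; separately 30, LiN(SiMe3)2, THF, −78 °C; combine, −78 °C to −20 °C
Reagents that add atoms: none
Why: acylation of a lithium tert-alkoxide by an acid chloride made under neutral conditions, the usual way to esterify hindered tertiary alcohols; the low temperature suppresses 1,2-silyl migration.

Step 21
Reactants: 33 (3R,4R)-4-(tert-butyldimethylsilyloxy)-3-methylhexa-1,5-dien-3-yl (3R,5S)-5-(tert-butyldimethylsilyloxy)-3-ethenyl-5-{(2R,5R)-2-methyl-5-[(1R)-1-(triethylsilyloxy)ethyl]oxolan-2-yl}pentanoate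
Product: 34 (3R,4R)-4-(tert-butyldimethylsilyloxy)-3-methylhexa-1,5-dien-3-yl (3R,5S)-5-(tert-butyldimethylsilyloxy)-3-ethenyl-5-{(2R,5R)-5-[(1R)-1-hydroxyethyl]-2-methyloxolan-2-yl}pentanoate
Conditions: HF·pyridine, pyridine, THF, 0 °C
Reagents that add atoms: none
Why: selective fluoride cleavage of the TES ether in the presence of two secondary TBS ethers and the tertiary allylic ester.

Step 22
Reactants: 34 (3R,4R)-4-(tert-butyldimethylsilyloxy)-3-methylhexa-1,5-dien-3-yl (3R,5S)-5-(tert-butyldimethylsilyloxy)-3-ethenyl-5-{(2R,5R)-5-[(1R)-1-hydroxyethyl]-2-methyloxolan-2-yl}pentanoate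
Product: 35 (3R,4R)-4-(tert-butyldimethylsilyloxy)-3-methylhexa-1,5-dien-3-yl (3R,5S)-5-[(2R,5R)-5-acetyl-2-methyloxolan-2-yl]-5-(tert-butyldimethylsilyloxy)-3-ethenylpentanoate
Conditions: Dess–Martin periodinane, NaHCO3, CH2Cl2, rt
Reagents that add atoms: none
Why: Dess–Martin oxidation of the C8 carbinol to the methyl ketone, erasing the temporary C8 stereocentre.

Step 23
Reactants: 35 (3R,4R)-4-(tert-butyldimethylsilyloxy)-3-methylhexa-1,5-dien-3-yl (3R,5S)-5-[(2R,5R)-5-acetyl-2-methyloxolan-2-yl]-5-(tert-butyldimethylsilyloxy)-3-ethenylpentanoate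
Product: 36 (3R,4R)-4-(tert-butyldimethylsilyloxy)-3-methylhexa-1,5-dien-3-yl (3R,5S)-5-(tert-butyldimethylsilyloxy)-3-ethenyl-5-{(2R,5R)-5-[(2R)-2-hydroxybut-3-en-2-yl]-2-methyloxolan-2-yl}pentanoate
Conditions: vinylmagnesium bromide (1.5 equiv), THF, −78 °C; NH4Cl
Reagents that add atoms: vinylmagnesium bromide, C=C[Mg]Br
Why: Cram chelation-controlled Grignard addition; magnesium bridges the ketone and ring A oxygens and the vinyl group adds anti to C6, setting C8 as R, while the hindered tertiary ester does not react at −78 °C.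

Step 24
Reactants: 36 (3R,4R)-4-(tert-butyldimethylsilyloxy)-3-methylhexa-1,5-dien-3-yl (3R,5S)-5-(tert-butyldimethylsilyloxy)-3-ethenyl-5-{(2R,5R)-5-[(2R)-2-hydroxybut-3-en-2-yl]-2-methyloxolan-2-yl}pentanoate
Product: 38 (1R,3S,4R,7R,8R,11R,12R)-tricyclic diene with rings A, B and C closed, C9=C10 and C13=C14 double bonds, C15 as CH2, 3-O-TBS, 11-O-TBS and free 8-OH, via oxepinone triene 37 (not isolated)
Conditions: second-generation Hoveyda–Grubbs catalyst RuCl2(H2IMes)(=CH-C6H4-2-OiPr) (2 × 10 mol %), toluene (0.5 mM), 80 °C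
Reagents that add atoms: none
Why: double ring-closing metathesis; the C1 and C12 vinyl groups should close the seven-membered lactone first (favoured over the eight-membered alternative), after which only the C8 and C11 vinyl groups remain to close ring C, helped by the free allylic hydroxyl at C8.

Step 25
Reactants: 38 (1R,3S,4R,7R,8R,11R,12R)-tricyclic diene with rings A, B and C closed
Product: 39 (1R,3S,4R,7R,8R,11R,12R)-saturated tricycle with C15 as CH2, 3-O-TBS, 11-O-TBS and free 8-OH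
Conditions: H2 (1 atm), [Ir(cod)(PCy3)(py)]PF6 (5 mol %), CH2Cl2, rt
Reagents that add atoms: none
Why: homogeneous hydrogenation of both disubstituted alkenes with a cationic iridium catalyst, which avoids hydrogenolysis of the allylic C–O bonds; no stereocentre is formed.

Step 26
Reactants: 39 (1R,3S,4R,7R,8R,11R,12R)-saturated tricycle with C15 as CH2
Product: 42 (1R,3S,4R,7R,8R,11R,12R)-α-methylene lactone with 3-O-TBS, 11-O-TBS and free 8-OH, via Mannich base 40 (not isolated), via trimethylammonium iodide 41 (not isolated)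
Conditions: LiN(iPr)2 (2.5 equiv), THF, −78 °C; CH2=NMe2 I (Eschenmoser's salt), −78 °C to rt; then MeI, MeOH, rt; then NaHCO3 (aq), CH2Cl2
Reagents that add atoms: N,N-dimethylmethyleneiminium iodide, C=[N+](C)C.[I-]
Why: Eschenmoser methylenation; the lactone enolate (C15 is the only enolisable position) undergoes a Mannich reaction, and quaternisation followed by elimination of trimethylamine gives the exocyclic alkene.

Step 27
Reactants: 42 (1R,3S,4R,7R,8R,11R,12R)-α-methylene lactone with 3-O-TBS and 11-O-TBS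
Product: 43 (1R,3S,4R,7R,8R,11R,12R)-3,8,11-triol α-methylene lactone
Conditions: HF·pyridine (excess), THF, 0 °C to rt
Reagents that add atoms: none
Why: acidic fluoride desilylation, which avoids the basic alkoxides that could add to the α-methylene lactone.

Step 28
Reactants: 43 (1R,3S,4R,7R,8R,11R,12R)-3,8,11-triol α-methylene lactone
Product: 44 CNP0343714.1 (target)
Conditions: Ac2O, pyridine, DMAP (cat.), CH2Cl2, 0 °C to rt
Reagents that add atoms: acetic anhydride, CC(=O)OC(C)=O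
Why: acetylation of the two secondary hydroxyls (C3, C11); the tertiary C8 hydroxyl reacts far more slowly and should stay free.

**Compound list**

1 | (2S)-1-(benzyloxy)propan-2-ol | C[C@H](O)COCc1ccccc1 | starting material
2 | bromoacetic acid | OC(=O)CBr | starting material
3 | {[(2S)-1-(benzyloxy)propan-2-yl]oxy}acetic acid | C[C@H](OCC(=O)O)COCc1ccccc1 | intermediate
4 | (4S)-4-benzyl-1,3-oxazolidin-2-one | O=C1N[C@@H](Cc2ccccc2)CO1 | starting material
5 | mixed pivalic anhydride of 3 (not isolated) | C[C@H](OCC(=O)OC(=O)C(C)(C)C)COCc1ccccc1 | intermediate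
6 | (4S)-4-benzyl-3-({[(2S)-1-(benzyloxy)propan-2-yl]oxy}acetyl)-1,3-oxazolidin-2-one | C[C@H](OCC(=O)N1[C@@H](Cc2ccccc2)COC1=O)COCc1ccccc1 | intermediate
7 | acetaldehyde | CC=O | starting material
8 | dibutylboron Z-enolate of 6 (not isolated) | C[C@H](O/C=C(\OB(CCCC)CCCC)N1[C@@H](Cc2ccccc2)COC1=O)COCc1ccccc1 | intermediate
9 | (4S)-4-benzyl-3-[(2S,3R)-2-{[(2S)-1-(benzyloxy)propan-2-yl]oxy}-3-hydroxybutanoyl]-1,3-oxazolidin-2-one | C[C@H](O[C@@H]([C@@H](C)O)C(=O)N1[C@@H](Cc2ccccc2)COC1=O)COCc1ccccc1 | intermediate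
10 | 3-O-TES ether of 9 | C[C@H](O[C@@H]([C@@H](C)O[Si](CC)(CC)CC)C(=O)N1[C@@H](Cc2ccccc2)COC1=O)COCc1ccccc1 | intermediate
11 | (2S,3R)-2-{[(2S)-1-(benzyloxy)propan-2-yl]oxy}-3-(triethylsilyloxy)butanoic acid | C[C@H](O[C@@H]([C@@H](C)O[Si](CC)(CC)CC)C(=O)O)COCc1ccccc1 | intermediate
12 | isobutyl carbonic mixed anhydride of 11 (not isolated) | C[C@H](O[C@@H]([C@@H](C)O[Si](CC)(CC)CC)C(=O)OC(=O)OCC(C)C)COCc1ccccc1 | intermediate
13 | (3S,4R)-3-{[(2S)-1-(benzyloxy)propan-2-yl]oxy}-1-diazo-4-(triethylsilyloxy)pentan-2-one | C[C@H](O[C@@H]([C@@H](C)O[Si](CC)(CC)CC)C(=O)C=[N+]=[N-])COCc1ccccc1 | intermediate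
14 | (2S,5R)-5-[(benzyloxy)methyl]-5-methyl-2-[(1R)-1-(triethylsilyloxy)ethyl]oxolan-3-one | C[C@@H](O[Si](CC)(CC)CC)[C@@H]1O[C@@](C)(COCc2ccccc2)CC1=O | intermediate
15 | 4-methylbenzenesulfonylhydrazone of 14 (not isolated) | C[C@@H](O[Si](CC)(CC)CC)[C@@H]1O[C@@](C)(COCc2ccccc2)CC1=NNS(=O)(=O)c1ccc(C)cc1 | intermediate
16 | (2R,5R)-2-[(benzyloxy)methyl]-2-methyl-5-[(1R)-1-(triethylsilyloxy)ethyl]oxolane | C[C@@H](O[Si](CC)(CC)CC)[C@@H]1O[C@@](C)(COCc2ccccc2)CC1 | intermediate
17 | {(2R,5R)-2-methyl-5-[(1R)-1-(triethylsilyloxy)ethyl]oxolan-2-yl}methanol | C[C@@H](O[Si](CC)(CC)CC)[C@@H]1O[C@@](C)(CO)CC1 | intermediate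
18 | (2R,5R)-2-methyl-5-[(1R)-1-(triethylsilyloxy)ethyl]oxolane-2-carbaldehyde | C[C@@H](O[Si](CC)(CC)CC)[C@@H]1O[C@@](C)(C=O)CC1 | intermediate
19 | (1S)-1-{(2R,5R)-2-methyl-5-[(1R)-1-(triethylsilyloxy)ethyl]oxolan-2-yl}but-3-en-1-ol | C[C@@H](O[Si](CC)(CC)CC)[C@@H]1O[C@@](C)([C@@H](O)CC=C)CC1 | intermediate
20 | O-TBS ether of 19 | C[C@@H](O[Si](CC)(CC)CC)[C@@H]1O[C@@](C)([C@@H](O[Si](C)(C)C(C)(C)C)CC=C)CC1 | intermediate
21 | acrylic acid | C=CC(=O)O | starting material
22 | acrylic pivalic anhydride (not isolated) | C=CC(=O)OC(=O)C(C)(C)C | intermediate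
23 | (4S)-4-benzyl-3-(prop-2-enoyl)-1,3-oxazolidin-2-one | C=CC(=O)N1[C@@H](Cc2ccccc2)COC1=O | intermediate
24 | (4S)-4-benzyl-3-[(2E,5S)-5-(TBS-oxy)-5-{(2R,5R)-2-methyl-5-[(1R)-1-(TES-oxy)ethyl]oxolan-2-yl}pent-2-enoyl]-1,3-oxazolidin-2-one | C[C@@H](O[Si](CC)(CC)CC)[C@@H]1O[C@@](C)([C@@H](O[Si](C)(C)C(C)(C)C)C/C=C/C(=O)N2[C@@H](Cc3ccccc3)COC2=O)CC1 | intermediate
25 | (4S)-4-benzyl-3-[(3R,5S)-5-(TBS-oxy)-3-ethenyl-5-{(2R,5R)-2-methyl-5-[(1R)-1-(TES-oxy)ethyl]oxolan-2-yl}pentanoyl]-1,3-oxazolidin-2-one | C[C@@H](O[Si](CC)(CC)CC)[C@@H]1O[C@@](C)([C@@H](O[Si](C)(C)C(C)(C)C)C[C@@H](C=C)CC(=O)N2[C@@H](Cc3ccccc3)COC2=O)CC1 | intermediate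
26 | (3R,5S)-5-(TBS-oxy)-3-ethenyl-5-{(2R,5R)-2-methyl-5-[(1R)-1-(TES-oxy)ethyl]oxolan-2-yl}pentanoic acid | C[C@@H](O[Si](CC)(CC)CC)[C@@H]1O[C@@](C)([C@@H](O[Si](C)(C)C(C)(C)C)C[C@@H](C=C)CC(=O)O)CC1 | intermediate
27 | (3R,4R)-hexa-1,5-diene-3,4-diol | C=C[C@@H](O)[C@H](O)C=C | starting material
28 | (3R,4R)-4-(TBS-oxy)hexa-1,5-dien-3-ol | C=C[C@@H](O)[C@H](O[Si](C)(C)C(C)(C)C)C=C | intermediate
29 | (4R)-4-(TBS-oxy)hexa-1,5-dien-3-one | C=CC(=O)[C@H](O[Si](C)(C)C(C)(C)C)C=C | intermediate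
30 | (3R,4R)-4-(TBS-oxy)-3-methylhexa-1,5-dien-3-ol | C=C[C@@](C)(O)[C@H](O[Si](C)(C)C(C)(C)C)C=C | intermediate
31 | acid chloride of 26 (not isolated) | C[C@@H](O[Si](CC)(CC)CC)[C@@H]1O[C@@](C)([C@@H](O[Si](C)(C)C(C)(C)C)C[C@@H](C=C)CC(=O)Cl)CC1 | intermediate
32 | lithium alkoxide of 30 (not isolated) | C=C[C@@](C)(O[Li])[C@H](O[Si](C)(C)C(C)(C)C)C=C | intermediate
33 | ester of acid 26 with the tertiary hydroxyl of 30 | C[C@@H](O[Si](CC)(CC)CC)[C@@H]1O[C@@](C)([C@@H](O[Si](C)(C)C(C)(C)C)C[C@@H](C=C)CC(=O)O[C@](C)(C=C)[C@H](O[Si](C)(C)C(C)(C)C)C=C)CC1 | intermediate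
34 | ester 33 with the C8 TES ether cleaved to the (1R)-1-hydroxyethyl group | C[C@@H](O)[C@@H]1O[C@@](C)([C@@H](O[Si](C)(C)C(C)(C)C)C[C@@H](C=C)CC(=O)O[C@](C)(C=C)[C@H](O[Si](C)(C)C(C)(C)C)C=C)CC1 | intermediate
35 | ester 34 oxidised to the C8 methyl ketone (5-acetyl on ring A) | CC(=O)[C@@H]1O[C@@](C)([C@@H](O[Si](C)(C)C(C)(C)C)C[C@@H](C=C)CC(=O)O[C@](C)(C=C)[C@H](O[Si](C)(C)C(C)(C)C)C=C)CC1 | intermediate
36 | tetraene ester with the (2R)-2-hydroxybut-3-en-2-yl group on ring A | C=C[C@@](C)(O)[C@@H]1O[C@@](C)([C@@H](O[Si](C)(C)C(C)(C)C)C[C@@H](C=C)CC(=O)O[C@](C)(C=C)[C@H](O[Si](C)(C)C(C)(C)C)C=C)CC1 | intermediate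
37 | (4R,7R)-4,7-dihydrooxepin-2(3H)-one triene: ring B closed, C8 and C11 vinyl groups open (not isolated) | C=C[C@@](C)(O)[C@@H]1O[C@@](C)([C@@H](O[Si](C)(C)C(C)(C)C)C[C@H]2C=C[C@](C)([C@H](O[Si](C)(C)C(C)(C)C)C=C)OC(=O)C2)CC1 | intermediate
38 | (1R,3S,4R,7R,8R,11R,12R)-tricyclic diene (C9=C10, C13=C14), C15 as CH2, 3,11-bis-O-TBS, 8-OH | C1C(=O)O[C@]2(C)C=C[C@@H]1C[C@H](O[Si](C)(C)C(C)(C)C)[C@@]1(C)CC[C@@H](O1)[C@](C)(O)C=C[C@H]2O[Si](C)(C)C(C)(C)C | intermediate
39 | (1R,3S,4R,7R,8R,11R,12R)-saturated tricycle, C15 as CH2, 3,11-bis-O-TBS, 8-OH | C1C(=O)O[C@]2(C)CC[C@@H]1C[C@H](O[Si](C)(C)C(C)(C)C)[C@@]1(C)CC[C@@H](O1)[C@](C)(O)CC[C@H]2O[Si](C)(C)C(C)(C)C | intermediate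
40 | 15-(dimethylaminomethyl) derivative of 39 (not isolated) | CN(C)CC1C(=O)O[C@]2(C)CC[C@@H]1C[C@H](O[Si](C)(C)C(C)(C)C)[C@@]1(C)CC[C@@H](O1)[C@](C)(O)CC[C@H]2O[Si](C)(C)C(C)(C)C | intermediate
41 | trimethylammonium iodide of 40 (not isolated) | C[N+](C)(C)CC1C(=O)O[C@]2(C)CC[C@@H]1C[C@H](O[Si](C)(C)C(C)(C)C)[C@@]1(C)CC[C@@H](O1)[C@](C)(O)CC[C@H]2O[Si](C)(C)C(C)(C)C.[I-] | intermediate
42 | 15-methylene lactone, 3,11-bis-O-TBS, 8-OH | C=C1C(=O)O[C@]2(C)CC[C@@H]1C[C@H](O[Si](C)(C)C(C)(C)C)[C@@]1(C)CC[C@@H](O1)[C@](C)(O)CC[C@H]2O[Si](C)(C)C(C)(C)C | intermediate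
43 | 15-methylene lactone 3,8,11-triol | C=C1C(=O)O[C@]2(C)CC[C@@H]1C[C@H](O)[C@@]1(C)CC[C@@H](O1)[C@](C)(O)CC[C@H]2O | intermediate
44 | CNP0343714.1 | C=C1C(=O)O[C@]2(C)CC[C@@H]1C[C@H](OC(C)=O)[C@@]1(C)CC[C@@H](O1)[C@](C)(O)CC[C@H]2OC(C)=O | target

**Step count and risks**

Total step count: 28. Longest linear sequence: 24 steps (steps 1–12, 14–16, 20–28).

Three steps most likely to fail:

1. Step 24 (double ring closure). The closure of ring C joins two hindered allylic alkenes (one on the fully substituted C8, one on C11 next to the fully substituted C12), so slow macrocyclisation, oligomerisation or mispairing of the four vinyl groups may win.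

2. Step 20 (esterification). Acylation of the very hindered tertiary alkoxide may be incomplete, or silyl migration from O11 to O12 may divert the acyl group. Fallback: set out from 30 and 20, form the C12–O–C16 bond with a small ketene-type reagent, and build C1 afterwards. Heating 30 with Meldrum's acid (toluene, 100 °C) should give the malonic half-ester F1, and trimethylsilyldiazomethane its methyl ester F2. Cross-metathesis of 20 with (Z)-but-2-ene-1,4-diyl bis(methyl carbonate) should give the (E)-allylic carbonate F3. Branched-selective allylic alkylation of the sodium enolate of F2 with F3 ([Ir(cod)Cl]2 with a BINOL-derived phosphoramidite, ligand enantiomer chosen for the 1S product) should give the malonate F4 as a mixture of C15 epimers. Krapcho demethoxycarbonylation (LiCl, wet DMSO, 140 °C) removes the extra ester, and the fallback comes back to the route at 33.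

3. Step 8 (deoxygenation). Enolisation of the α-alkoxy ketone during hydrazone formation may epimerise C7, or the hydrazone anion may expel the ring oxygen by β-elimination. Fallback: set out from 14 and remove the oxygen by a radical path. NaBH4 (MeOH, 0 °C) should give the epimeric oxolan-3-ols F5, and NaH, CS2, then MeI the S-methyl xanthates F6. Barton–McCombie reduction (Bu3SnH, AIBN, toluene, 90 °C) comes back to the route at 16.

Further compounds
F1 | step 20 | malonic acid mono ester of 30 | C=C[C@@](C)(OC(=O)CC(=O)O)[C@H](O[Si](C)(C)C(C)(C)C)C=C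
F2 | step 20 | methyl malonate mixed ester of 30 | C=C[C@@](C)(OC(=O)CC(=O)OC)[C@H](O[Si](C)(C)C(C)(C)C)C=C
F3 | step 20 | (E)-allylic methyl carbonate from 20 | C[C@@H](O[Si](CC)(CC)CC)[C@@H]1O[C@@](C)([C@@H](O[Si](C)(C)C(C)(C)C)C/C=C/COC(=O)OC)CC1
F4 | step 20 | branched allylation product, methoxycarbonyl derivative of 33 at C15 | C[C@@H](O[Si](CC)(CC)CC)[C@@H]1O[C@@](C)([C@@H](O[Si](C)(C)C(C)(C)C)C[C@@H](C=C)C(C(=O)OC)C(=O)O[C@](C)(C=C)[C@H](O[Si](C)(C)C(C)(C)C)C=C)CC1
F5 | step 8 | oxolan-3-ols from reduction of 14 (C6 epimers) | C[C@@H](O[Si](CC)(CC)CC)[C@@H]1O[C@@](C)(COCc2ccccc2)CC1O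
F6 | step 8 | S-methyl xanthates of F5 | C[C@@H](O[Si](CC)(CC)CC)[C@@H]1O[C@@](C)(COCc2ccccc2)CC1OC(=S)SC
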